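Retrosynthetic overview (drimane numbering: C1–C10 decalin, C4 gem-dimethyl, C5/C10 ring fusion, C11 benzylic CH2)
- Target ⇐ regioselective sulfation and debenzylation ⇐ C8 enol triflate → methyl (C7=C8 alkene) ⇐ C9–C11 bond by alkylation of the C9 enolate of bicyclic enone 11 with aryl bromide 17, anti to the angular methyl group.
- Decalone 10 ⇐ ring A closed last through the C1–C10 bond: a tertiary C10 radical (from a C10 carboxylic acid, lost as CO2) adds to C1 of a C1=C2(SO2Ph) alkene tethered through C5–C4–C3.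
- The feature that allows this is the quaternary ring-fusion carbon C10 next to the C1 methylene: C10 can be a planar tertiary radical on a preformed ring B, and C1 the free terminus of an electron-poor alkene.
- Ring B, the C5 stereocenter and C4 come from (1R,5R)-verbenone: its cyclobutane C–C bond is cleaved, which frees the gem-dimethyl carbon as C4 and leaves C5 untouched.
- Ring order: ring B (from verbenone), then ring A (key step), then attachment of the arene.

Key step: step 5

Remark: compound 9 is carried as a mixture of epimers at its sulfonyl-bearing carbon (removed in step 6), and the target is set free as the hydrogen sulfate only in the last operation, its sodium salt 26 being the form to store.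

Step 1
Reactants: 1 (1R,5R)-verbenone
Product: 2 (1R,4S,5S)-4-ethenyl-4,6,6-trimethylbicyclo[3.1.1]heptan-2-one
Conditions: CH2=CHMgBr, CuI (cat.), THF, −40 to 0 °C; then 1 M HCl
Reagents that add atoms: vinylmagnesium bromide C=C[Mg]Br
Why: Copper-catalysed conjugate addition of the Grignard reagent to the enone should occur on the face away from the gem-dimethyl bridge and makes C10 quaternary with a vinyl group as a latent carboxyl group (the C10 configuration is erased in step 5).

Step 2
Reactants: 2 vinyl ketone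
Product: 4 (3S,4R)-3-ethenyl-4-(2-iodopropan-2-yl)-3-methylcyclohexan-1-one, via silyl enol ether 3 (not isolated)
Conditions: Me3SiI, CH2Cl2, −40 to 0 °C; then 1 M HCl, THF, 0 °C
Reagents that add atoms: iodotrimethylsilane C[Si](C)(C)I
Why: O-Silylation of the ketone should trigger heterolysis of the strained cyclobutane bond between the α-bridgehead and the gem-dimethyl carbon (Lewis-acid-mediated cyclobutane fragmentation of a nopinone), which gives the tertiary iodide at C4 and leaves C5 untouched.

Step 3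
Reactants: 4 tertiary iodide; 5 2,3-bis(phenylsulfonyl)prop-1-ene
Product: 6 (3S,4S)-3-ethenyl-3-methyl-4-[2-methyl-4-(phenylsulfonyl)pent-4-en-2-yl]cyclohexan-1-one
Conditions: (Bu3Sn)2, hν, benzene, rt
Reagents that add atoms: none
Why: The tertiary C4 radical formed by iodine abstraction adds to the CH2 terminus of 5 and the adduct expels a sulfonyl radical (radical allylation by addition–fragmentation), which installs C3, C2 and C1 as an α-sulfonyl alkene.

Step 4
Reactants: 6 vinyl ketone
Product: 8 (1R,2S)-1-methyl-2-[2-methyl-4-(phenylsulfonyl)pent-4-en-2-yl]-5-oxocyclohexane-1-carboxylic acid, via keto aldehyde 7 (not isolated)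
Conditions: O3, CH2Cl2/MeOH, −78 °C; Me2S; then NaClO2, NaH2PO4, 2-methyl-2-butene, t-BuOH/H2O, 0 °C to rt
Reagents that add atoms: ozone [O-][O+]=O; sodium chlorite [Na+].[O-]Cl=O
Why: Ozonolysis should cleave the electron-rich vinyl group much faster than the electron-poor sulfonyl alkene, and Pinnick oxidation of the aldehyde in the same flask gives the tertiary acid.

Step 5
Reactants: 8 keto acid
Product: 9 (4aS,8aS)-5,5,8a-trimethyl-7-(phenylsulfonyl)octahydronaphthalen-2(1H)-one (trans-fused, epimers at C7)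
Conditions: [Ir(dF(CF3)ppy)2(dtbbpy)]PF6 (cat.), K2HPO4, DMF, blue LEDs, rt
Reagents that add atoms: none
Why: The carboxylate of 8 is oxidised by the photoexcited trivalent iridium complex and loses CO2 to give the tertiary C10 radical, which adds to C1, the unsubstituted terminus of the C1=C2(SO2Ph) alkene held by the C5–C4–C3 tether; the α-sulfonyl radical is then reduced by divalent iridium and protonated. The closest known reaction type is the photoredox decarboxylative conjugate addition (Giese reaction) of tertiary acids, which is used to make quaternary carbons and is run here intramolecularly. Ring A closes in the 6-endo-trig mode. The new stereocenter C10 is set by substrate control from C5: in a chair-like transition state ring B stays a chair with the bulky CMe2 tether equatorial, C1 bonds on the face syn to H-5 and the methyl group becomes axial, the trans-decalin arrangement also reached in radical polyene cyclizations; the configuration of C10 in 8 does not matter because the radical is planar. The step needs 6-endo over 5-exo closure, which the sulfonyl group on C2 secures (polarity-matched attack at the CH2 terminus, a stabilised adduct radical and a fully substituted 5-exo position), and trans over cis ring fusion, for which the equatorial tether is the controlling element.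

Step 6
Reactants: 9 sulfonyl decalone
Product: 10 (4aS,8aR)-5,5,8a-trimethyloctahydronaphthalen-2(1H)-one
Conditions: Na(Hg), Na2HPO4, MeOH/THF, −20 °C
Reagents that add atoms: none
Why: Reductive desulfonylation by electron transfer from sodium amalgam removes the activating group from C2, and any carbinol formed by over-reduction at C8 would be re-oxidised by IBX in step 7.

Step 7
Reactants: 10 decalone
Product: 11 (4aS,8aR)-5,5,8a-trimethyl-4a,5,6,7,8,8a-hexahydronaphthalen-2(1H)-one
Conditions: IBX, DMSO/PhF, 70 °C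
Reagents that add atoms: none
Why: IBX dehydrogenation of the ketone can only run toward C7–C6 because C9 has no β-hydrogen (C10 is quaternary), so the enone forms regiospecifically and blocks C7 for the later enolisation.

Step 8
Reactants: 12 2,5-dibromobenzene-1,4-diol
Product: 13 1,4-dibromo-2,5-bis(methoxymethoxy)benzene
Conditions: MOMCl, i-Pr2NEt, CH2Cl2, 0 °C to rt
Reagents that add atoms: chloromethyl methyl ether COCCl
Why: O-Alkylation of both phenols with the chloromethyl ether gives the bis-acetal, which later directs the lithiation and is removable without touching benzyl ethers.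

Step 9
Reactants: 13 dibromide
Product: 14 1,4-bis(benzyloxy)-2,5-bis(methoxymethoxy)benzene
Conditions: BnOH, Pd2(dba)3 (cat.), RockPhos, Cs2CO3, toluene, 90 °C
Reagents that add atoms: benzyl alcohol OCc1ccccc1
Why: Palladium-catalysed C–O cross-coupling (Buchwald–Hartwig etherification) with a bulky biaryl phosphine should replace both bromides of the electron-rich arene by benzyloxy groups.

Step 10
Reactants: 14 tetraether
Product: 16 [3,6-bis(benzyloxy)-2,5-bis(methoxymethoxy)phenyl]methanol, via aryllithium 15 (not isolated)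
Conditions: n-BuLi, TMEDA, THF, −78 to −20 °C; (CH2O)n, −78 °C to rt; H2O
Reagents that add atoms: formaldehyde C=O
Why: Directed ortho-metalation occurs at one of the two equivalent ring positions flanked by an acetal and a benzyloxy group, and the aryllithium is hydroxymethylated by formaldehyde.

Step 11
Reactants: 16 benzylic alcohol
Product: 17 1,4-bis(benzyloxy)-2-(bromomethyl)-3,6-bis(methoxymethoxy)benzene
Conditions: CBr4, PPh3, CH2Cl2, 0 °C
Reagents that add atoms: carbon tetrabromide BrC(Br)(Br)Br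
Why: The Appel reaction converts the benzylic alcohol into the bromide under acid-free conditions that spare the acetals (the bromide is used crude).

Step 12
Reactants: 11 enone; 17 aryl bromide
Product: 19 (1S,4aS,8aS)-1-{[3,6-bis(benzyloxy)-2,5-bis(methoxymethoxy)phenyl]methyl}-5,5,8a-trimethyl-4a,5,6,7,8,8a-hexahydronaphthalen-2(1H)-one, via lithium dienolate 18 (not isolated)
Conditions: LiN(iPr)2, THF, −78 °C; then 17, DMPU, −78 to −30 °C
Reagents that add atoms: none
Why: Kinetic α'-deprotonation of the enone gives the cross-conjugated dienolate at C9, whose alkylation by the benzylic bromide should occur on the face anti to the axial C10 methyl group (substrate control), setting the C9 stereocenter with the arylmethyl group trans to that methyl.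

Step 13
Reactants: 19 benzylated enone
Product: 21 (1S,4aS,8aS)-1-{[3,6-bis(benzyloxy)-2,5-bis(methoxymethoxy)phenyl]methyl}-5,5,8a-trimethyl-1,4,4a,5,6,7,8,8a-octahydronaphthalen-2-yl trifluoromethanesulfonate, via lithium enolate 20 (not isolated)
Conditions: Li[HB(s-Bu)3], THF, −78 °C; then PhNTf2, −78 to 0 °C; H2O
Reagents that add atoms: N-phenylbis(trifluoromethanesulfonimide) O=S(=O)(N(c1ccccc1)S(=O)(=O)C(F)(F)F)C(F)(F)F
Why: Conjugate hydride reduction of the enone generates the C7–C8 enolate regiospecifically, and its O-triflation fixes the alkene position without enolisation toward C9, so C9 is not epimerised.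

Step 14
Reactants: 21 enol triflate
Product: 22 1,4-bis(benzyloxy)-2,5-bis(methoxymethoxy)-3-{[(1R,4aS,8aS)-2,5,5,8a-tetramethyl-1,4,4a,5,6,7,8,8a-octahydronaphthalen-1-yl]methyl}benzene
Conditions: Me2CuLi, Et2O/THF, −20 to 0 °C
Reagents that add atoms: lithium dimethylcuprate [Li+].C[Cu-]C
Why: Cross-coupling of the enol triflate with the Gilman cuprate replaces the triflate by methyl with retention of the alkene position, completing the C7=C8 alkene with its C8 methyl group.

Step 15
Reactants: 22 bis-acetal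
Product: 23 3,6-bis(benzyloxy)-2-{[(1R,4aS,8aS)-2,5,5,8a-tetramethyl-1,4,4a,5,6,7,8,8a-octahydronaphthalen-1-yl]methyl}benzene-1,4-diol
Conditions: ZnBr2, n-PrSH, CH2Cl2, 0 °C
Reagents that add atoms: none
Why: Lewis-acid-assisted transfer of the methoxymethyl groups to the thiol cleaves both acetals quickly under conditions too mild to isomerise the alkene or cleave benzyl ethers (the hydroquinone is kept under argon).

Step 16
Reactants: 23 diol
Product: 25 sodium 2,5-bis(benzyloxy)-4-hydroxy-3-{[(1R,4aS,8aS)-2,5,5,8a-tetramethyl-1,4,4a,5,6,7,8,8a-octahydronaphthalen-1-yl]methyl}phenyl sulfate, via pyridinium sulfate 24 (not isolated)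
Conditions: SO3·pyridine, pyridine, 0 °C to rt; then aq. NaHCO3
Reagents that add atoms: sulfur trioxide–pyridine complex [O-]S(=O)(=O)[n+]1ccccc1; sodium hydrogen carbonate [Na+].OC([O-])=O
Why: O-Sulfation should take place at the phenol that has a ring hydrogen as neighbour, because the other phenol is flanked by the bulky terpenylmethyl group and a benzyloxy group.

Step 17
Reactants: 25 sodium sulfate
Product: 27 2,4,5-trihydroxy-3-{[(1R,4aS,8aS)-2,5,5,8a-tetramethyl-1,4,4a,5,6,7,8,8a-octahydronaphthalen-1-yl]methyl}phenyl hydrogen sulfate, via sodium sulfate 26 (not isolated)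
Conditions: H2 (1 atm), Pd/C, EtOAc/MeOH, rt; then 1 M HCl (1 equiv), 0 °C
Reagents that add atoms: none
Why: Hydrogenolysis removes the two benzyl ethers while the hindered trisubstituted alkene and the sulfate monoester should survive, and one equivalent of acid sets the hydrogen sulfate free.

Compound list
1 | (1R,5R)-4,6,6-trimethylbicyclo[3.1.1]hept-3-en-2-one, (+)-verbenone | CC1=CC(=O)[C@@H]2C[C@H]1C2(C)C | starting material
2 | (1R,4S,5S)-4-ethenyl-4,6,6-trimethylbicyclo[3.1.1]heptan-2-one (vinyl anti to the gem-dimethyl bridge) | C=C[C@]1(C)CC(=O)[C@@H]2C[C@H]1C2(C)C | intermediate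
3 | {[(4R,5S)-5-ethenyl-4-(2-iodopropan-2-yl)-5-methylcyclohex-1-en-1-yl]oxy}trimethylsilane | C[Si](C)(C)OC1=CC[C@@H](C(C)(C)I)[C@](C)(C=C)C1 | intermediate
4 | (3S,4R)-3-ethenyl-4-(2-iodopropan-2-yl)-3-methylcyclohexan-1-one | O=C1C[C@@](C)(C=C)[C@H](C(C)(C)I)CC1 | intermediate
5 | 2,3-bis(phenylsulfonyl)prop-1-ene | C=C(CS(=O)(=O)c1ccccc1)S(=O)(=O)c1ccccc1 | starting material
6 | (3S,4S)-3-ethenyl-3-methyl-4-[2-methyl-4-(phenylsulfonyl)pent-4-en-2-yl]cyclohexan-1-one | O=C1C[C@@](C)(C=C)[C@H](C(C)(C)CC(=C)S(=O)(=O)c2ccccc2)CC1 | intermediate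
7 | (1R,2S)-1-methyl-2-[2-methyl-4-(phenylsulfonyl)pent-4-en-2-yl]-5-oxocyclohexane-1-carbaldehyde | O=C1C[C@@](C)(C=O)[C@H](C(C)(C)CC(=C)S(=O)(=O)c2ccccc2)CC1 | intermediate
8 | (1R,2S)-1-methyl-2-[2-methyl-4-(phenylsulfonyl)pent-4-en-2-yl]-5-oxocyclohexane-1-carboxylic acid | O=C1C[C@@](C)(C(=O)O)[C@H](C(C)(C)CC(=C)S(=O)(=O)c2ccccc2)CC1 | intermediate
9 | (4aS,8aS)-5,5,8a-trimethyl-7-(phenylsulfonyl)octahydronaphthalen-2(1H)-one, trans-fused, epimers at C7 | O=C1CC[C@H]2C(C)(C)CC(S(=O)(=O)c3ccccc3)C[C@]2(C)C1 | intermediate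
10 | (4aS,8aR)-5,5,8a-trimethyloctahydronaphthalen-2(1H)-one, trans-fused | O=C1CC[C@H]2C(C)(C)CCC[C@]2(C)C1 | intermediate
11 | (4aS,8aR)-5,5,8a-trimethyl-4a,5,6,7,8,8a-hexahydronaphthalen-2(1H)-one | O=C1C=C[C@H]2C(C)(C)CCC[C@]2(C)C1 | intermediate
12 | 2,5-dibromobenzene-1,4-diol | Oc1cc(Br)c(O)cc1Br | starting material
13 | 1,4-dibromo-2,5-bis(methoxymethoxy)benzene | COCOc1cc(Br)c(OCOC)cc1Br | intermediate
14 | 1,4-bis(benzyloxy)-2,5-bis(methoxymethoxy)benzene | COCOc1cc(OCc2ccccc2)c(OCOC)cc1OCc1ccccc1 | intermediate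
15 | [3,6-bis(benzyloxy)-2,5-bis(methoxymethoxy)phenyl]lithium | [Li]c1c(OCOC)c(OCc2ccccc2)cc(OCOC)c1OCc1ccccc1 | intermediate
16 | [3,6-bis(benzyloxy)-2,5-bis(methoxymethoxy)phenyl]methanol | OCc1c(OCOC)c(OCc2ccccc2)cc(OCOC)c1OCc1ccccc1 | intermediate
17 | 1,4-bis(benzyloxy)-2-(bromomethyl)-3,6-bis(methoxymethoxy)benzene | BrCc1c(OCOC)c(OCc2ccccc2)cc(OCOC)c1OCc1ccccc1 | intermediate
18 | lithium dienolate of 11 (O–Li on C8, C8=C9 and C6=C7 double bonds) | [Li]OC=1C=C[C@H]2C(C)(C)CCC[C@]2(C)C=1 | intermediate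
19 | (1S,4aS,8aS)-1-{[3,6-bis(benzyloxy)-2,5-bis(methoxymethoxy)phenyl]methyl}-5,5,8a-trimethyl-4a,5,6,7,8,8a-hexahydronaphthalen-2(1H)-one | O=C1C=C[C@H]2C(C)(C)CCC[C@]2(C)[C@@H]1Cc1c(OCOC)c(OCc3ccccc3)cc(OCOC)c1OCc1ccccc1 | intermediate
20 | lithium enolate from conjugate reduction of 19 (O–Li on C8, C7=C8 double bond) | [Li]OC1=CC[C@H]2C(C)(C)CCC[C@]2(C)[C@@H]1Cc1c(OCOC)c(OCc3ccccc3)cc(OCOC)c1OCc1ccccc1 | intermediate
21 | (1S,4aS,8aS)-1-{[3,6-bis(benzyloxy)-2,5-bis(methoxymethoxy)phenyl]methyl}-5,5,8a-trimethyl-1,4,4a,5,6,7,8,8a-octahydronaphthalen-2-yl trifluoromethanesulfonate | O=S(=O)(OC1=CC[C@H]2C(C)(C)CCC[C@]2(C)[C@@H]1Cc1c(OCOC)c(OCc3ccccc3)cc(OCOC)c1OCc1ccccc1)C(F)(F)F | intermediate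
22 | 1,4-bis(benzyloxy)-2,5-bis(methoxymethoxy)-3-{[(1R,4aS,8aS)-2,5,5,8a-tetramethyl-1,4,4a,5,6,7,8,8a-octahydronaphthalen-1-yl]methyl}benzene | CC1=CC[C@H]2C(C)(C)CCC[C@]2(C)[C@@H]1Cc1c(OCOC)c(OCc3ccccc3)cc(OCOC)c1OCc1ccccc1 | intermediate
23 | 3,6-bis(benzyloxy)-2-{[(1R,4aS,8aS)-2,5,5,8a-tetramethyl-1,4,4a,5,6,7,8,8a-octahydronaphthalen-1-yl]methyl}benzene-1,4-diol | CC1=CC[C@H]2C(C)(C)CCC[C@]2(C)[C@@H]1Cc1c(O)c(OCc3ccccc3)cc(O)c1OCc1ccccc1 | intermediate
24 | pyridinium 2,5-bis(benzyloxy)-4-hydroxy-3-{[(1R,4aS,8aS)-2,5,5,8a-tetramethyl-1,4,4a,5,6,7,8,8a-octahydronaphthalen-1-yl]methyl}phenyl sulfate | CC1=CC[C@H]2C(C)(C)CCC[C@]2(C)[C@@H]1Cc1c(O)c(OCc3ccccc3)cc(OS(=O)(=O)[O-])c1OCc1ccccc1.c1cc[nH+]cc1 | intermediate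
25 | sodium 2,5-bis(benzyloxy)-4-hydroxy-3-{[(1R,4aS,8aS)-2,5,5,8a-tetramethyl-1,4,4a,5,6,7,8,8a-octahydronaphthalen-1-yl]methyl}phenyl sulfate | CC1=CC[C@H]2C(C)(C)CCC[C@]2(C)[C@@H]1Cc1c(O)c(OCc3ccccc3)cc(OS(=O)(=O)[O-])c1OCc1ccccc1.[Na+] | intermediate
26 | sodium 2,4,5-trihydroxy-3-{[(1R,4aS,8aS)-2,5,5,8a-tetramethyl-1,4,4a,5,6,7,8,8a-octahydronaphthalen-1-yl]methyl}phenyl sulfate | CC1=CC[C@H]2C(C)(C)CCC[C@]2(C)[C@@H]1Cc1c(O)c(O)cc(OS(=O)(=O)[O-])c1O.[Na+] | intermediate
27 | 2,4,5-trihydroxy-3-{[(1R,4aS,8aS)-2,5,5,8a-tetramethyl-1,4,4a,5,6,7,8,8a-octahydronaphthalen-1-yl]methyl}phenyl hydrogen sulfate | CC1=CC[C@H]2C(C)(C)CCC[C@]2(C)[C@@H]1Cc1c(O)c(O)cc(OS(=O)(=O)O)c1O | target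

Total step count: 17 (13 on the terpenoid line, 4 for the aryl bromide). Longest linear sequence: 13 steps (steps 1–7 and 12–17).

Steps most likely to fail

Step 5. The ring closure may show poor facial selectivity at C10 (cis- instead of trans-ring fusion), and the tertiary radical may be reduced before it cyclises. The fallback places the C10 substituent on the bicycle, where the gem-dimethyl bridge fixes the face, and closes ring A from a C4 cation instead. It sets out from 1: Hosomi–Sakurai conjugate allylation (allyltrimethylsilane, TiCl4, CH2Cl2, −78 °C) should give (1R,4R,5R)-4,6,6-trimethyl-4-(prop-2-en-1-yl)bicyclo[3.1.1]heptan-2-one F1 with the allyl group anti to the bridge. Treatment of the isolated ketone with TiCl4 at 0 °C should then open the cyclobutane; the tertiary C4 cation is captured by the terminal alkene carbon (cation–olefin cyclisation, chloride trapping at C2) to give trans-fused (4aS,8aS)-7-chloro-5,5,8a-trimethyloctahydronaphthalen-2(1H)-one F2. Radical dechlorination (Bu3SnH, AIBN, benzene, 80 °C) brings the material back to the route at 10.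

Step 3. The tertiary iodide may lose HI to the isopropenyl compound faster than it enters the radical chain, and the product alkene may take up a second radical. The fallback generates the C4 radical from an alkene instead of a halide and sets out from 2. Cyclobutane opening with BF3·OEt2, Zn(OAc)2 and Ac2O should give (4S,5S)-5-ethenyl-5-methyl-4-(prop-1-en-2-yl)cyclohex-1-en-1-yl acetate F3; methanolysis (K2CO3, MeOH) gives (3S,4S)-3-ethenyl-3-methyl-4-(prop-1-en-2-yl)cyclohexan-1-one F4. Hydrogen-atom transfer to the 1,1-disubstituted alkene (Fe(acac)3, PhSiH3, EtOH, 60 °C; the monosubstituted vinyl group reacts far more slowly) in the presence of 5 then gives the same addition–fragmentation and returns to the route at 6.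

Step 16. Sulfation may fail to distinguish the two phenols or may go on to the bis-sulfate, and the hydroquinone may be oxidised by air during handling. The fallback uses a protected, neutral sulfate that can be purified and sets out from 23. 2,2,2-Trichloroethyl chlorosulfate with DMAP and Et3N in THF should give 2,5-bis(benzyloxy)-4-hydroxy-3-{[(1R,4aS,8aS)-2,5,5,8a-tetramethyl-1,4,4a,5,6,7,8,8a-octahydronaphthalen-1-yl]methyl}phenyl 2,2,2-trichloroethyl sulfate F5, which is separated from any regioisomer by chromatography. Transfer hydrogenolysis (Pd/C, HCO2NH4, MeOH) removes the trichloroethyl group and both benzyl ethers to give ammonium 2,4,5-trihydroxy-3-{[(1R,4aS,8aS)-2,5,5,8a-tetramethyl-1,4,4a,5,6,7,8,8a-octahydronaphthalen-1-yl]methyl}phenyl sulfate F6; one equivalent of HCl brings the material back to the route at 27.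

Further compounds
F1 | step 5 | (1R,4R,5R)-4,6,6-trimethyl-4-(prop-2-en-1-yl)bicyclo[3.1.1]heptan-2-one | C=CC[C@]1(C)CC(=O)[C@@H]2C[C@H]1C2(C)C
F2 | step 5 | (4aS,8aS)-7-chloro-5,5,8a-trimethyloctahydronaphthalen-2(1H)-one, epimers at C7 | O=C1CC[C@H]2C(C)(C)CC(Cl)C[C@]2(C)C1
F3 | step 3 | (4S,5S)-5-ethenyl-5-methyl-4-(prop-1-en-2-yl)cyclohex-1-en-1-yl acetate | CC(=O)OC1=CC[C@@H](C(C)=C)[C@](C)(C=C)C1
F4 | step 3 | (3S,4S)-3-ethenyl-3-methyl-4-(prop-1-en-2-yl)cyclohexan-1-one | O=C1C[C@@](C)(C=C)[C@H](C(C)=C)CC1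
F5 | step 16 | 2,5-bis(benzyloxy)-4-hydroxy-3-{[(1R,4aS,8aS)-2,5,5,8a-tetramethyl-1,4,4a,5,6,7,8,8a-octahydronaphthalen-1-yl]methyl}phenyl 2,2,2-trichloroethyl sulfate | CC1=CC[C@H]2C(C)(C)CCC[C@]2(C)[C@@H]1Cc1c(O)c(OCc3ccccc3)cc(OS(=O)(=O)OCC(Cl)(Cl)Cl)c1OCc1ccccc1
F6 | step 16 | ammonium 2,4,5-trihydroxy-3-{[(1R,4aS,8aS)-2,5,5,8a-tetramethyl-1,4,4a,5,6,7,8,8a-octahydronaphthalen-1-yl]methyl}phenyl sulfate | CC1=CC[C@H]2C(C)(C)CCC[C@]2(C)[C@@H]1Cc1c(O)c(O)cc(OS(=O)(=O)[O-])c1O.[NH4+]
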